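One percent of the substrate charged is my unit, and I follow it to a fork: capture by first nucleophile gives target, capture by second nucleophile gives other capture product.

in all of them: substrate 0.86 M; second nucleophile 1.72 M
- birch: first nucleophile 1.03 M; the very flask that is asked about, followed so far
- larch: first nucleophile 0.69 M; run made earlier
- flask: first nucleophile 1.03 M; time 30 h

| run | time / h | other capture product / % | target / % |
|---|---|---|---|
| birch | 2.50 | 33.1 | 31.9 |
| birch | 5.00 | 41.6 | 37.5 |
| birch | 6.00 | 42.2 | 37.8 |
| birch | 10.0 | 43.6 | 38.4 |
| larch | 4.00 | 49.5 | 29.4 |
| larch | 10.0 | 54.5 | 30.9 |
| larch | 20.0 | 54.0 | 30.9 |
| larch | 30.0 | 54.3 | 31.1 |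

(readings scatter by 0.3 percentage points)

- the analysis behind the earlier runs scatters by 0.3 percentage points, standard deviation

* share of other capture product in other capture product plus target at 80 s
* share of other capture product in other capture product plus target at 30 h

The odds at that fork are a selectivity factor times free second over free first nucleophile, both in fractions of the substrate charge. Substrate charge cancels from these odds at the start. With the two products near level, a relative error in either nucleophile charge or in the factor reaches the share scaled by a quarter, so the factor has to be good, and a scatter of 0.3 percentage points on 31.9% costs it little.

Taking each free nucleophile as its charge less its own product, the birch reading at 2.50 h gives 0.546 for the factor, other capture product over target, divided by free second over free first nucleophile. Since 80 s is far shorter than 2.50 h, I use the charges, and my share for this flask is 47.7%. Late, the larch share reads 63.8% at 10.0 h and 63.6% at 30.0 h, so I take the birch reading at 10.0 h, 53.2%, as my share for 30 h.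

The forecast says 49% at 80 s and 53.4% at 30 h, higher than mine at both times, holding that “the end state is stable”.

The flask gives 45.0% at 80 s and 53.1% at 30 h; at 30 h it holds substrate 0% and side product 17.8%, each side product counted as two.

    substrate → intermediate (k = 0.540 h⁻¹)
    first nucleophile + intermediate → target (k = 450 M⁻¹ h⁻¹)
    second nucleophile + intermediate → other capture product (k = 220 M⁻¹ h⁻¹)
    substrate + target → side product (k = 0.290 M⁻¹ h⁻¹)

The factor 0.546 put my share at 47.7% at 80 s, and the flask stands 2.7 points below that. In a neighbour flask with 3.37 equiv of second nucleophile to substrate, the factor gives 60.6% at 80 s; that neighbour computes to 58.0%.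

All runs come from a simulation on assumed constants.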